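**Plan**
1. Cuts: the C3–O ester bond comes off last. Then C4a–C8a and C5–C6 are cut together, which opens both rings to an acyclic N-(buta-1,3-dienyl) carbamate carrying a Z-alkene. Further back: N1–C8a (crotonaldehyde), C5=C6 (alkyne) and C4–C5 (epoxide plus acetylide).
2. Enabling feature: the carbocycle C4a–C5–C6–C7–C8–C8a carries N1 on C8a, C4 on C4a and the side chain on C5, all on one face. This is the imprint of a 1-amidodiene (N1–C8a=C8–C7=C6) adding to a Z-alkene (C4a=C5), with N1–C2–C3–C4 of the piperidine ring as the tether.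
3. Forward: an alanine-derived anti amino epoxide and the side-chain acetylide are joined to the full C14 chain. Semihydrogenation and N-dienylation follow, and one thermal step closes the carbocycle and the piperidine ring together. Hydrogenation, acylation at O3 and deprotection finish the synthesis.
4. Stereochemistry: C2 comes from L-alanine, C3 from a chelation-controlled ketone reduction and C5′ from (R)-2-propyloxirane. C4a, C5 and C8a come from the cycloaddition (Z geometry, endo tether, A(1,3) strain at C2).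

Key step: step 10

Assumption: the target is made as the free base drawn; ring positions follow decahydroquinoline numbering (N1, C2–C8a) and the side-chain carbons are primed (C1′–C8′).

**Route**

Step 1
Reactants: 1 Boc-L-alanine N-methoxy-N-methylamide
Product: 2 tert-butyl N-[(2S)-4-chloro-3-oxobutan-2-yl]carbamate
Conditions: ICH2Cl (3 equiv), MeLi·LiBr (3 equiv), THF, −78 °C; aq. NH4Cl
Reagents that add atoms: chloroiodomethane, ClCI
Why: Carbenoid homologation of a Weinreb amide: chloromethyllithium from iodine–lithium exchange should add once because the chelated tetrahedral adduct persists until the quench, and the N-lithiated carbamate should protect the alanine stereocentre from enolisation.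

Step 2
Reactants: 2 tert-butyl N-[(2S)-4-chloro-3-oxobutan-2-yl]carbamate
Product: 3 tert-butyl N-[(2S,3S)-4-chloro-3-hydroxybutan-2-yl]carbamate
Conditions: LiAlH(O-t-Bu)3, EtOH, −78 °C; recrystallise
Reagents that add atoms: none
Why: Chelation-controlled hydride reduction (Cram cyclic model) of the carbamate-protected α-amino ketone should deliver hydride to the face of the lithium-bridged chelate that carries H and not methyl, setting C3 as the anti (2S,3S) chlorohydrin.

Step 3
Reactants: 3 tert-butyl N-[(2S,3S)-4-chloro-3-hydroxybutan-2-yl]carbamate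
Product: 4 tert-butyl N-[(1S)-1-[(2S)-oxiran-2-yl]ethyl]carbamate
Conditions: KOH, EtOH, 0 → 23 °C
Reagents that add atoms: none
Why: Intramolecular Williamson etherification (3-exo-tet displacement of chloride by the alkoxide) should close the epoxide at the CH2 carbon without touching either stereocentre.

Step 4
Reactants: 5 (R)-2-propyloxirane; 6 (5-chloropent-1-yn-1-yl)trimethylsilane
Product: 9 (4R)-dec-9-yn-4-ol, via Grignard reagent 7 (not isolated), via silylalkynol 8 (not isolated)
Conditions: 6, Mg, THF, reflux; CuI (10 mol %), 5, THF, −30 → 0 °C; then MeOH, K2CO3, 23 °C; aq. NH4Cl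
Reagents that add atoms: none
Why: Copper-catalysed SN2 opening of a terminal epoxide by a primary Grignard reagent should occur only at the CH2 carbon, so the carbinol centre is untouched, and methoxide-induced protodesilylation then frees the terminal alkyne.

Step 5
Reactants: 9 (4R)-dec-9-yn-4-ol
Product: 10 tert-butyl{[(4R)-dec-9-yn-4-yl]oxy}diphenylsilane
Conditions: TBDPSCl, imidazole, DMF, 23 °C
Reagents that add atoms: tert-butyl(chloro)diphenylsilane, CC(C)(C)[Si](Cl)(c1ccccc1)c1ccccc1
Why: Imidazole-promoted silylation of a secondary alcohol should give a silyl ether robust enough for the acetylide, triflate, amide-base, thermal and acidic steps that follow.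

Step 6
Reactants: 10 tert-butyl{[(4R)-dec-9-yn-4-yl]oxy}diphenylsilane (2.5 equiv); 4 tert-butyl N-[(1S)-1-[(2S)-oxiran-2-yl]ethyl]carbamate
Product: 12 tert-butyl N-[(2S,3R,11R)-11-[(tert-butyldiphenylsilyl)oxy]-3-hydroxytetradec-5-yn-2-yl]carbamate, via lithium acetylide 11 (not isolated)
Conditions: 10, n-BuLi, THF, −78 °C; BF3·OEt2; then 4, −78 °C; aq. NH4Cl (surplus 10 recovered)
Reagents that add atoms: none
Why: BF3-promoted alkynylation of an epoxide by a lithium acetylide should open the unsubstituted carbon at −78 °C; one equivalent of acetylide is sacrificed to the carbamate N–H, and C3 keeps its configuration because it is not the site of attack.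

Step 7
Reactants: 12 tert-butyl N-[(2S,3R,11R)-11-[(tert-butyldiphenylsilyl)oxy]-3-hydroxytetradec-5-yn-2-yl]carbamate
Product: 13 tert-butyl N-[(2S,3R,5Z,11R)-11-[(tert-butyldiphenylsilyl)oxy]-3-hydroxytetradec-5-en-2-yl]carbamate
Conditions: H2 (1 atm), Pd/CaCO3 poisoned with Pb(OAc)2 (Lindlar catalyst), quinoline, EtOAc, 23 °C
Reagents that add atoms: none
Why: Lindlar semihydrogenation (syn delivery of hydrogen on the poisoned palladium surface) should stop at the Z-alkene whose geometry later fixes the C4a/C5 relationship.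

Step 8
Reactants: 13 tert-butyl N-[(2S,3R,5Z,11R)-11-[(tert-butyldiphenylsilyl)oxy]-3-hydroxytetradec-5-en-2-yl]carbamate
Product: 15 (2S,3R,5Z,11R)-3-[(tert-butyldimethylsilyl)oxy]-11-[(tert-butyldiphenylsilyl)oxy]tetradec-5-en-2-amine, via silyl carbamate 14 (not isolated)
Conditions: TBSOTf (3 equiv), 2,6-lutidine, CH2Cl2, 0 → 23 °C; then MeOH, 23 °C; aq. NaHCO3
Reagents that add atoms: tert-butyldimethylsilyl trifluoromethanesulfonate, CC(C)(C)[Si](C)(C)OS(=O)(=O)C(F)(F)F
Why: Silyl triflate-mediated O-silylation and Boc-to-silyl-carbamate exchange (loss of isobutene), followed by methanolysis and decarboxylation, should free the amine without protic acid, so both silyl ethers and the Z-alkene survive.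

Step 9
Reactants: 15 (2S,3R,5Z,11R)-3-[(tert-butyldimethylsilyl)oxy]-11-[(tert-butyldiphenylsilyl)oxy]tetradec-5-en-2-amine; 16 (E)-but-2-enal
Product: 19 benzyl N-[(1E)-buta-1,3-dien-1-yl]-N-[(2S,3R,5Z,11R)-3-[(tert-butyldimethylsilyl)oxy]-11-[(tert-butyldiphenylsilyl)oxy]tetradec-5-en-2-yl]carbamate, via crotonaldimine 17 (not isolated), via sodium azadienide 18 (not isolated)
Conditions: 16, MgSO4, CH2Cl2, 0 → 23 °C; filter, concentrate; NaN(SiMe3)2, THF, −78 °C; CbzCl, −78 → 0 °C
Reagents that add atoms: benzyl chloroformate, O=C(Cl)OCc1ccccc1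
Why: Imine condensation, γ-deprotonation to the 1-azapentadienyl anion and N-acylation by the chloroformate (dienamide synthesis from an α,β-unsaturated imine) should give the E-configured N-acyl 1-amino-1,3-diene, the hindered tertiary C2–H being less acidic kinetically than the γ-methyl so that the alanine centre is kept.

Step 10
Reactants: 19 benzyl N-[(1E)-buta-1,3-dien-1-yl]-N-[(2S,3R,5Z,11R)-3-[(tert-butyldimethylsilyl)oxy]-11-[(tert-butyldiphenylsilyl)oxy]tetradec-5-en-2-yl]carbamate
Product: 20 benzyl (2S,3R,4aS,5S,8aR)-3-[(tert-butyldimethylsilyl)oxy]-5-[(5R)-5-[(tert-butyldiphenylsilyl)oxy]octyl]-2-methyl-3,4,4a,5,6,8a-hexahydroquinoline-1(2H)-carboxylate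
Conditions: toluene (0.01 M), N,O-bis(trimethylsilyl)acetamide (0.2 equiv), BHT (5 mol %), silylated sealed tube, 205 °C, 20 h
Reagents that add atoms: none
Why: A thermal, concerted, suprafacial intramolecular [4+2] cycloaddition joins C8a of the E-dienyl carbamate to C4a and C6 to C5 of the tethered Z-alkene; the closest known reaction type is the intramolecular Diels–Alder reaction of N-acyl-N-alkenyl 1-amino-1,3-dienes with unactivated alkenes, which delivers cis-fused octahydroquinolines on heating to about 200 °C. The cyclohexene ring closes by the cycloaddition itself (both new bonds are ring bonds), and the piperidine ring closes through the C4a–C8a bond with the four-atom N1–C2–C3–C4 tether in a chair-like array (type 1 mode, tether on the diene terminus). C4a and C5 are set relative to each other by the Z geometry of the dienophile, which is carried over unchanged and places C4 and the side chain cis. C8a is set relative to C4a by the tether-endo transition state open to the E-dienamide, which gives the cis ring fusion. The absolute sense of all three comes from C2: A(1,3) strain with the planar carbamate holds C2–H in the amide plane and the methyl group perpendicular to it, so the tether and alkene reach C8a from the face anti to the methyl, leaving methyl and C8 cis on the piperidine ring, while the C3 silyl ether lies anti to the methyl and does not oppose this. The step needs endo over exo tether orientation and a single diene face, which the planar N-acyl group and the two tether stereocentres should secure; silylated glass, the silylating acid scavenger and BHT should suppress acid- and radical-induced loss of the dienyl carbamate.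

Step 11
Reactants: 20 benzyl (2S,3R,4aS,5S,8aR)-3-[(tert-butyldimethylsilyl)oxy]-5-[(5R)-5-[(tert-butyldiphenylsilyl)oxy]octyl]-2-methyl-3,4,4a,5,6,8a-hexahydroquinoline-1(2H)-carboxylate
Product: 22 tert-butyl (2S,3R,4aS,5S,8aR)-3-[(tert-butyldimethylsilyl)oxy]-5-[(5R)-5-[(tert-butyldiphenylsilyl)oxy]octyl]-2-methyloctahydroquinoline-1(2H)-carboxylate, via secondary amine 21 (not isolated)
Conditions: H2 (1 atm), Pd/C, Boc2O, EtOAc, 23 °C; filter; 50 °C
Reagents that add atoms: di-tert-butyl dicarbonate, CC(C)(C)OC(=O)OC(=O)OC(C)(C)C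
Why: Heterogeneous hydrogenation should saturate the cis-disubstituted C7=C8 alkene and hydrogenolyse the benzyl carbamate in one operation, and the freed secondary amine is trapped in the same flask as its Boc carbamate (hydrogenolysis with in situ N-acylation) without affecting any stereocentre.

Step 12
Reactants: 22 tert-butyl (2S,3R,4aS,5S,8aR)-3-[(tert-butyldimethylsilyl)oxy]-5-[(5R)-5-[(tert-butyldiphenylsilyl)oxy]octyl]-2-methyloctahydroquinoline-1(2H)-carboxylate
Product: 23 tert-butyl (2S,3R,4aS,5S,8aR)-5-[(5R)-5-[(tert-butyldiphenylsilyl)oxy]octyl]-3-hydroxy-2-methyloctahydroquinoline-1(2H)-carboxylate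
Conditions: CSA (0.3 equiv), MeOH/CH2Cl2 (1:1), 0 → 23 °C
Reagents that add atoms: none
Why: Acid-catalysed methanolysis of a silyl ether should remove the TBS group selectively because a TBDPS ether is far more stable to acid, and catalytic sulfonic acid in methanol should not cleave the Boc group.

Step 13
Reactants: 23 tert-butyl (2S,3R,4aS,5S,8aR)-5-[(5R)-5-[(tert-butyldiphenylsilyl)oxy]octyl]-3-hydroxy-2-methyloctahydroquinoline-1(2H)-carboxylate; 24 (2E,4E)-octa-2,4-dienoic acid
Product: 26 tert-butyl (2S,3R,4aS,5S,8aR)-5-[(5R)-5-[(tert-butyldiphenylsilyl)oxy]octyl]-2-methyl-3-{[(2E,4E)-octa-2,4-dienoyl]oxy}octahydroquinoline-1(2H)-carboxylate, via mixed anhydride 25 (not isolated)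
Conditions: 24, 2,4,6-trichlorobenzoyl chloride, Et3N, THF, 23 °C; then 23, DMAP, toluene, 23 → 50 °C
Reagents that add atoms: none
Why: Yamaguchi esterification through the mixed trichlorobenzoic anhydride and an acylpyridinium should acylate the hindered secondary C3 alcohol with retention, the nitrogen being blocked as its carbamate.

Step 14
Reactants: 26 tert-butyl (2S,3R,4aS,5S,8aR)-5-[(5R)-5-[(tert-butyldiphenylsilyl)oxy]octyl]-2-methyl-3-{[(2E,4E)-octa-2,4-dienoyl]oxy}octahydroquinoline-1(2H)-carboxylate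
Product: 27 tert-butyl (2S,3R,4aS,5S,8aR)-5-[(5R)-5-hydroxyoctyl]-2-methyl-3-{[(2E,4E)-octa-2,4-dienoyl]oxy}octahydroquinoline-1(2H)-carboxylate
Conditions: HF·pyridine, pyridine, THF, 0 → 23 °C
Reagents that add atoms: none
Why: Fluoride-mediated Si–O cleavage under buffered conditions should free the side-chain alcohol without touching the dienoate or the carbamate.

Step 15
Reactants: 27 tert-butyl (2S,3R,4aS,5S,8aR)-5-[(5R)-5-hydroxyoctyl]-2-methyl-3-{[(2E,4E)-octa-2,4-dienoyl]oxy}octahydroquinoline-1(2H)-carboxylate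
Product: 28 lepadin H
Conditions: TFA/CH2Cl2 (1:4), 0 °C; cold aq. NaHCO3
Reagents that add atoms: none
Why: Acidolysis of the tert-butyl carbamate (loss of isobutene and CO2) should give the ammonium salt, which cannot undergo O-to-N acyl shift, and cold bicarbonate work-up then liberates the free base.

**Compound list**
1 | tert-butyl N-[(2S)-1-[methoxy(methyl)amino]-1-oxopropan-2-yl]carbamate (Boc-L-alanine N-methoxy-N-methylamide) | C[C@H](NC(=O)OC(C)(C)C)C(=O)N(C)OC | starting material
2 | tert-butyl N-[(2S)-4-chloro-3-oxobutan-2-yl]carbamate | C[C@H](NC(=O)OC(C)(C)C)C(=O)CCl | intermediate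
3 | tert-butyl N-[(2S,3S)-4-chloro-3-hydroxybutan-2-yl]carbamate | C[C@H](NC(=O)OC(C)(C)C)[C@H](O)CCl | intermediate
4 | tert-butyl N-[(1S)-1-[(2S)-oxiran-2-yl]ethyl]carbamate | C[C@H](NC(=O)OC(C)(C)C)[C@H]1CO1 | intermediate
5 | (R)-2-propyloxirane | CCC[C@@H]1CO1 | starting material
6 | (5-chloropent-1-yn-1-yl)trimethylsilane | C[Si](C)(C)C#CCCCCl | starting material
7 | [5-(trimethylsilyl)pent-4-yn-1-yl]magnesium chloride | C[Si](C)(C)C#CCCC[Mg]Cl | intermediate
8 | (4R)-10-(trimethylsilyl)dec-9-yn-4-ol | C[Si](C)(C)C#CCCCC[C@H](O)CCC | intermediate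
9 | (4R)-dec-9-yn-4-ol | C#CCCCC[C@H](O)CCC | intermediate
10 | tert-butyl{[(4R)-dec-9-yn-4-yl]oxy}diphenylsilane | C#CCCCC[C@H](O[Si](c1ccccc1)(c1ccccc1)C(C)(C)C)CCC | intermediate
11 | lithium (7R)-7-[(tert-butyldiphenylsilyl)oxy]dec-1-yn-1-ide | [Li]C#CCCCC[C@H](O[Si](c1ccccc1)(c1ccccc1)C(C)(C)C)CCC | intermediate
12 | tert-butyl N-[(2S,3R,11R)-11-[(tert-butyldiphenylsilyl)oxy]-3-hydroxytetradec-5-yn-2-yl]carbamate | C[C@H](NC(=O)OC(C)(C)C)[C@H](O)CC#CCCCC[C@H](O[Si](c1ccccc1)(c1ccccc1)C(C)(C)C)CCC | intermediate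
13 | tert-butyl N-[(2S,3R,5Z,11R)-11-[(tert-butyldiphenylsilyl)oxy]-3-hydroxytetradec-5-en-2-yl]carbamate | C[C@H](NC(=O)OC(C)(C)C)[C@H](O)C/C=C\CCCC[C@H](O[Si](c1ccccc1)(c1ccccc1)C(C)(C)C)CCC | intermediate
14 | tert-butyldimethylsilyl N-[(2S,3R,5Z,11R)-3-[(tert-butyldimethylsilyl)oxy]-11-[(tert-butyldiphenylsilyl)oxy]tetradec-5-en-2-yl]carbamate | C[C@H](NC(=O)O[Si](C)(C)C(C)(C)C)[C@H](O[Si](C)(C)C(C)(C)C)C/C=C\CCCC[C@H](O[Si](c1ccccc1)(c1ccccc1)C(C)(C)C)CCC | intermediate
15 | (2S,3R,5Z,11R)-3-[(tert-butyldimethylsilyl)oxy]-11-[(tert-butyldiphenylsilyl)oxy]tetradec-5-en-2-amine | C[C@H](N)[C@H](O[Si](C)(C)C(C)(C)C)C/C=C\CCCC[C@H](O[Si](c1ccccc1)(c1ccccc1)C(C)(C)C)CCC | intermediate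
16 | (E)-but-2-enal | C/C=C/C=O | starting material
17 | (1E,2E)-N-[(2S,3R,5Z,11R)-3-[(tert-butyldimethylsilyl)oxy]-11-[(tert-butyldiphenylsilyl)oxy]tetradec-5-en-2-yl]but-2-en-1-imine | C/C=C/C=N/[C@@H](C)[C@H](O[Si](C)(C)C(C)(C)C)C/C=C\CCCC[C@H](O[Si](c1ccccc1)(c1ccccc1)C(C)(C)C)CCC | intermediate
18 | sodium [(1E)-buta-1,3-dien-1-yl][(2S,3R,5Z,11R)-3-[(tert-butyldimethylsilyl)oxy]-11-[(tert-butyldiphenylsilyl)oxy]tetradec-5-en-2-yl]azanide | [Na+].C=C/C=C/[N-][C@@H](C)[C@H](O[Si](C)(C)C(C)(C)C)C/C=C\CCCC[C@H](O[Si](c1ccccc1)(c1ccccc1)C(C)(C)C)CCC | intermediate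
19 | benzyl N-[(1E)-buta-1,3-dien-1-yl]-N-[(2S,3R,5Z,11R)-3-[(tert-butyldimethylsilyl)oxy]-11-[(tert-butyldiphenylsilyl)oxy]tetradec-5-en-2-yl]carbamate | C=C/C=C/N(C(=O)OCc1ccccc1)[C@@H](C)[C@H](O[Si](C)(C)C(C)(C)C)C/C=C\CCCC[C@H](O[Si](c1ccccc1)(c1ccccc1)C(C)(C)C)CCC | intermediate
20 | benzyl (2S,3R,4aS,5S,8aR)-3-[(tert-butyldimethylsilyl)oxy]-5-[(5R)-5-[(tert-butyldiphenylsilyl)oxy]octyl]-2-methyl-3,4,4a,5,6,8a-hexahydroquinoline-1(2H)-carboxylate | CC(C)(C)[Si](C)(C)O[C@@H]1C[C@H]2[C@@H](CCCC[C@H](O[Si](c3ccccc3)(c3ccccc3)C(C)(C)C)CCC)CC=C[C@H]2N(C(=O)OCc2ccccc2)[C@H]1C | intermediate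
21 | (2S,3R,4aS,5S,8aR)-3-[(tert-butyldimethylsilyl)oxy]-5-[(5R)-5-[(tert-butyldiphenylsilyl)oxy]octyl]-2-methyldecahydroquinoline | CC(C)(C)[Si](C)(C)O[C@@H]1C[C@H]2[C@@H](CCCC[C@H](O[Si](c3ccccc3)(c3ccccc3)C(C)(C)C)CCC)CCC[C@H]2N[C@H]1C | intermediate
22 | tert-butyl (2S,3R,4aS,5S,8aR)-3-[(tert-butyldimethylsilyl)oxy]-5-[(5R)-5-[(tert-butyldiphenylsilyl)oxy]octyl]-2-methyloctahydroquinoline-1(2H)-carboxylate | CC(C)(C)[Si](C)(C)O[C@@H]1C[C@H]2[C@@H](CCCC[C@H](O[Si](c3ccccc3)(c3ccccc3)C(C)(C)C)CCC)CCC[C@H]2N(C(=O)OC(C)(C)C)[C@H]1C | intermediate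
23 | tert-butyl (2S,3R,4aS,5S,8aR)-5-[(5R)-5-[(tert-butyldiphenylsilyl)oxy]octyl]-3-hydroxy-2-methyloctahydroquinoline-1(2H)-carboxylate | O[C@@H]1C[C@H]2[C@@H](CCCC[C@H](O[Si](c3ccccc3)(c3ccccc3)C(C)(C)C)CCC)CCC[C@H]2N(C(=O)OC(C)(C)C)[C@H]1C | intermediate
24 | (2E,4E)-octa-2,4-dienoic acid | CCC/C=C/C=C/C(=O)O | starting material
25 | (2E,4E)-octa-2,4-dienoic 2,4,6-trichlorobenzoic anhydride | CCC/C=C/C=C/C(=O)OC(=O)c1c(Cl)cc(Cl)cc1Cl | intermediate
26 | tert-butyl (2S,3R,4aS,5S,8aR)-5-[(5R)-5-[(tert-butyldiphenylsilyl)oxy]octyl]-2-methyl-3-{[(2E,4E)-octa-2,4-dienoyl]oxy}octahydroquinoline-1(2H)-carboxylate | CCC/C=C/C=C/C(=O)O[C@@H]1C[C@H]2[C@@H](CCCC[C@H](O[Si](c3ccccc3)(c3ccccc3)C(C)(C)C)CCC)CCC[C@H]2N(C(=O)OC(C)(C)C)[C@H]1C | intermediate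
27 | tert-butyl (2S,3R,4aS,5S,8aR)-5-[(5R)-5-hydroxyoctyl]-2-methyl-3-{[(2E,4E)-octa-2,4-dienoyl]oxy}octahydroquinoline-1(2H)-carboxylate | CCC/C=C/C=C/C(=O)O[C@@H]1C[C@H]2[C@@H](CCCC[C@H](O)CCC)CCC[C@H]2N(C(=O)OC(C)(C)C)[C@H]1C | intermediate
28 | lepadin H, (2S,3R,4aS,5S,8aR)-5-[(5R)-5-hydroxyoctyl]-2-methyldecahydroquinolin-3-yl (2E,4E)-octa-2,4-dienoate | CCC/C=C/C=C/C(=O)O[C@@H]1C[C@H]2[C@@H](CCCC[C@H](O)CCC)CCC[C@H]2N[C@H]1C | target

**Count and risks**
Total: 15 steps. Longest linear sequence: 13 steps (steps 1–3, then 6–15, from compound 1); the side-chain branch (steps 4–5) joins at step 6.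

Most likely to fail, in order:

Step 10. The unactivated Z-alkene may add too slowly, so that geometric isomerisation, hydrogen shift or polymerisation of the dienyl carbamate competes; leakage through the tether-exo transition state would also erode the cis ring fusion. The fallback leaves the thermal pericyclic manifold and runs the same [4+2] as a rhodium-templated stepwise process (oxidative cyclisation of the diene–ene pair to a rhodacycle, then reductive elimination). Conditions would be [Rh(C8H14)2Cl]2 with P(OCH(CF3)2)3 in THF at about 55 °C, a known way to cyclise unactivated 1,3-diene–alkene pairs far below 200 °C. It sets out from 19 and comes back at 20 and makes no new compound (F0). Applying this catalysis to a dienyl carbamate and a 1,2-disubstituted Z-alkene is an untested extension, so the ring-fusion and facial outcome would have to be assigned before going on.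

Step 6. Proton transfer from the carbamate N–H may quench the acetylide, and the BF3-activated epoxide may be captured by the Boc carbonyl oxygen (cyclisation with inversion at C3) faster than by the alkyne. The fallback changes the bond that joins the two halves from C4–C5 to C5=C6. Epoxide 4 would be opened with an excess of inexpensive vinylmagnesium bromide and catalytic CuI to tert-butyl N-[(2S,3R)-3-hydroxyhex-5-en-2-yl]carbamate F1. Alkyne 10 would be semihydrogenated over Pd/CaCO3 poisoned with Pb(OAc)2 to the terminal alkene tert-butyl{[(4R)-dec-9-en-4-yl]oxy}diphenylsilane F2. Z-selective cross-metathesis of F1 with F2 would then give 13 directly with loss of ethene, and the route is rejoined there without step 7. The catalyst would be a cyclometalated ruthenium nitrate alkylidene of the Grubbs Z-selective type (N-adamantyl, N′-aryl imidazolinylidene chelate, 2-isopropoxybenzylidene).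

Step 9. Condensation of the α-branched amine may be incomplete, the azapentadienyl anion may be acylated at carbon or give the Z-dienamide, and the imine or product may hydrolyse on handling. The fallback reverses the order of N-acylation and C–N double-bond formation. Amine 15 would first be converted (CbzCl, aq. NaHCO3) into benzyl N-[(2S,3R,5Z,11R)-3-[(tert-butyldimethylsilyl)oxy]-11-[(tert-butyldiphenylsilyl)oxy]tetradec-5-en-2-yl]carbamate F3. This N–H carbamate would then be condensed with (E)-but-2-enal 16 under dehydrating acid catalysis (PPTS, toluene, reflux, 4 Å molecular sieves), the known route from N–H amides or carbamates and enals to N-acyl 1-amino-1,3-dienes by way of the N-acyl hemiaminal. This should give the thermodynamically preferred E-dienyl carbamate 19, where the route is rejoined.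

**Further compounds**
F0 | step 10 | none | none
F1 | step 6 | tert-butyl N-[(2S,3R)-3-hydroxyhex-5-en-2-yl]carbamate | C[C@H](NC(=O)OC(C)(C)C)[C@H](O)CC=C
F2 | step 6 | tert-butyl{[(4R)-dec-9-en-4-yl]oxy}diphenylsilane | C=CCCCC[C@H](O[Si](c1ccccc1)(c1ccccc1)C(C)(C)C)CCC
F3 | step 9 | benzyl N-[(2S,3R,5Z,11R)-3-[(tert-butyldimethylsilyl)oxy]-11-[(tert-butyldiphenylsilyl)oxy]tetradec-5-en-2-yl]carbamate | C[C@H](NC(=O)OCc1ccccc1)[C@H](O[Si](C)(C)C(C)(C)C)C/C=C\CCCC[C@H](O[Si](c1ccccc1)(c1ccccc1)C(C)(C)C)CCC
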